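**Plan**

- Retrosynthesis: the 4'-O-silyl ether is cut first. The C2-O and O-C1' bonds of the aryloxy link are then cut by taking the oxygen out, which restores the C2-C1' bond of a flavone. The C8-prenyl bond (back to an O5-prenyl ether), the O5-prenyl, O4'-Si and O7-CH3 bonds follow, ending at apigenin.
- Forward: rings A, B and C come intact from apigenin and no ring is built. The sequence is O7-methylation, O4'-silylation, O5-prenylation, para-Claisen-Cope shift of prenyl to C8, oxygen insertion between C2 and C1', and desilylation.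
- Enabling feature: C2 of the pyranone ring C becomes cationic when O4, flanked by the free O5-H, is silylated to a benzopyrylium ion. C2 carries ring B, whose C1' lies para to O4' and so migrates readily from carbon to a peroxide oxygen.
- Stereochemistry: the target has no stereocenter and no configured alkene. The stereogenic atoms that appear on the way (C6 of 8, C8 of 9, C2 of 14) are transient and racemic.

Key step: step 5

Remark on the chemistry: "prenyl" means 3-methylbut-2-en-1-yl throughout. No separate 5-O-silyl ether is made; the 5-OH is tied to the C4 oxygen by a diisopropylsilylene bridge inside the key step, and the 4'-oxygen carries a tert-butyldimethylsilyl (TBS) group.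

**Route**

Step 1
Reactants: 1 apigenin; 2 iodomethane
Product: 3 genkwanin (5-hydroxy-2-(4-hydroxyphenyl)-7-methoxychromen-4-one)
Conditions: MeI (1.05 equiv), K2CO3 (1.0 equiv), DMF, 0 °C to rt
Reagents that add atoms: iodomethane, CI
Why: Williamson etherification under acidity control: the 7-OH is a vinylogous carboxylic acid para to the C4 carbonyl and the most acidic hydroxyl of apigenin, so one equivalent of carbonate and iodomethane should alkylate it ahead of the 4'-OH and the chelated 5-OH.

Step 2
Reactants: 3 genkwanin; 4 tert-butyldimethylsilyl chloride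
Product: 5 2-[4-(tert-butyldimethylsilyloxy)phenyl]-5-hydroxy-7-methoxychromen-4-one
Conditions: TBSCl (1.1 equiv), imidazole, DMF, 0 °C to rt
Reagents that add atoms: tert-butyldimethylsilyl chloride, CC(C)(C)[Si](C)(C)Cl
Why: Silyl ether formation with silyl chloride and imidazole takes the free 4'-phenol, while the 5-OH, locked in a hydrogen bond to the C4 carbonyl, should not react under these mild conditions.

Step 3
Reactants: 5 2-[4-(tert-butyldimethylsilyloxy)phenyl]-5-hydroxy-7-methoxychromen-4-one; 6 3-methylbut-2-en-1-ol (prenyl alcohol)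
Product: 7 2-[4-(tert-butyldimethylsilyloxy)phenyl]-7-methoxy-5-(3-methylbut-2-enyloxy)chromen-4-one
Conditions: prenyl alcohol, PPh3, DIAD, THF, 0 °C to rt
Reagents that add atoms: 3-methylbut-2-en-1-ol, CC(C)=CCO
Why: Mitsunobu etherification is neutral, so the aryl silyl ether survives, and it is an established way to O-prenylate the chelated, weakly nucleophilic 5-OH of 5-hydroxyflavonoids without C-alkylation.

Step 4
Reactants: 7 2-[4-(tert-butyldimethylsilyloxy)phenyl]-7-methoxy-5-(3-methylbut-2-enyloxy)chromen-4-one
Product: 10 2-[4-(tert-butyldimethylsilyloxy)phenyl]-5-hydroxy-7-methoxy-8-prenylchromen-4-one, via ortho-dienone 8 (not isolated), via para-dienone 9 (not isolated)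
Conditions: Eu(fod)3 (10 mol %), NaHCO3, PhCl, 85 °C
Reagents that add atoms: none
Why: Lewis-acid-catalysed para-Claisen-Cope rearrangement: trivalent europium in Eu(fod)3 (the tris(heptafluoro-dimethyloctanedionate)) chelates O4 and O5 and promotes the [3,3] shift to C6, giving ortho-dienone 8 with a 1,1-dimethylallyl group that is too hindered to enolize quickly, so a second [3,3] (Cope) shift carries the chain to C8, para to O5, as a normal prenyl group in dienone 9, which tautomerizes to the phenol, the transient stereocenters being racemic and lost.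

Step 5
Reactants: 10 2-[4-(tert-butyldimethylsilyloxy)phenyl]-5-hydroxy-7-methoxy-8-prenylchromen-4-one; 11 diisopropylsilyl bis(trifluoromethanesulfonate); 12 bis(trimethylsilyl) peroxide
Product: 16 2-[4-(tert-butyldimethylsilyloxy)phenoxy]-5-hydroxy-7-methoxy-8-prenylchromen-4-one, via silylene-bridged flavylium triflate 13 (not isolated), via silylperoxy chromene 14 (not isolated), via aryloxy benzopyrylium triflate 15 (not isolated)
Conditions: iPr2Si(OTf)2 (1.1 equiv), 2,6-lutidine (1.1 equiv), CH2Cl2, rt; then Me3SiOOSiMe3 (1.5 equiv), -78 to -20 °C; then Et3N·3HF, -78 to 0 °C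
Reagents that add atoms: bis(trimethylsilyl) peroxide, C[Si](C)(C)OO[Si](C)(C)C
Why: Proposed new method: iPr2Si(OTf)2 bridges the free 5-OH and the C4 carbonyl oxygen to give the cyclic 4,5-silylenedioxyflavylium triflate 13, whose C2 takes up the silyl peroxide with release of Me3SiOTf to give perketal 14; Me3SiOTf then silylates the distal peroxide oxygen and the 4-siloxyphenyl group shifts from C2 to the proximal oxygen as (Me3Si)2O leaves, pushed by the ring-oxygen lone pair and the siloxydiene, so that C2-O and O-C1' form while C2-C1' breaks. The closest known chemistry is the Hock and Criegee rearrangement of benzylic hydroperoxides and peresters, the Baeyer-Villiger and Dakin oxidations run with Me3SiOOSiMe3 and Me3SiOTf, and the addition of silyl nucleophiles to C2 of silylene-bridged benzopyrylium ions made from 5-hydroxychromones. No ring of the product closes (the six-membered dioxasiline bridge is temporary and is cut by fluoride in the quench) and no stereocenter is created, because C2 of 14 returns to sp2 in the aromatic cation 15, which is stabilized by three oxygens. The step needs aryl migration to beat participation of the C3 enol-ether carbon (epoxide closure onto the peroxide or alkenyl shift with ring expansion): the para-siloxyaryl group can bridge as a phenonium ion, only its migration gives an aromatic pyrylium ion, and the conformer with the O-O bond antiperiplanar to C2-aryl is the least crowded. The prenyl alkene should survive because the silyl peroxide and silyl triflate pair oxidizes carbonyl-derived cations without epoxidizing alkenes, the lutidine keeps free TfOH away, and ring A is deactivated while the chromone is cationic. Et3N·3HF is used for the quench because fluoride attacks silicon and not C2 of 15, where water or an alcohol could expel the aryloxy group, and because this weakly acidic fluoride source should leave the aryl TBS ether in place.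

Step 6
Reactants: 16 2-[4-(tert-butyldimethylsilyloxy)phenoxy]-5-hydroxy-7-methoxy-8-prenylchromen-4-one
Product: 17 7-O-methylepimedonin G
Conditions: TBAF, AcOH (1:1), THF, 0 °C
Reagents that add atoms: none
Why: Fluoride-mediated desilylation of the aryl silyl ether, buffered with acetic acid so that neither fluoride nor the liberated phenoxide attacks C2 of the 2-aryloxychromone (a vinylogous carbonate) and the prenyl group is untouched.

**Compound list**

1 | apigenin | O=c1cc(-c2ccc(O)cc2)oc2cc(O)cc(O)c12 | starting material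
2 | iodomethane | CI | starting material
3 | genkwanin (5-hydroxy-2-(4-hydroxyphenyl)-7-methoxychromen-4-one) | COc1cc(O)c2c(=O)cc(-c3ccc(O)cc3)oc2c1 | intermediate
4 | tert-butyldimethylsilyl chloride | CC(C)(C)[Si](C)(C)Cl | starting material
5 | 2-[4-(tert-butyldimethylsilyloxy)phenyl]-5-hydroxy-7-methoxychromen-4-one | COc1cc(O)c2c(=O)cc(-c3ccc(O[Si](C)(C)C(C)(C)C)cc3)oc2c1 | intermediate
6 | 3-methylbut-2-en-1-ol (prenyl alcohol) | CC(C)=CCO | starting material
7 | 2-[4-(tert-butyldimethylsilyloxy)phenyl]-7-methoxy-5-(3-methylbut-2-enyloxy)chromen-4-one | COc1cc(OCC=C(C)C)c2c(=O)cc(-c3ccc(O[Si](C)(C)C(C)(C)C)cc3)oc2c1 | intermediate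
8 | ortho-dienone: racemic 2-[4-(tert-butyldimethylsilyloxy)phenyl]-7-methoxy-6-(2-methylbut-3-en-2-yl)-6H-chromene-4,5-dione | COC1=CC2=C(C(=O)C1C(C)(C)C=C)C(=O)C=C(O2)c1ccc(O[Si](C)(C)C(C)(C)C)cc1 | intermediate
9 | para-dienone: racemic 2-[4-(tert-butyldimethylsilyloxy)phenyl]-7-methoxy-8-(3-methylbut-2-enyl)-8H-chromene-4,5-dione | COC1=CC(=O)C2=C(OC(=CC2=O)c2ccc(O[Si](C)(C)C(C)(C)C)cc2)C1CC=C(C)C | intermediate
10 | 2-[4-(tert-butyldimethylsilyloxy)phenyl]-5-hydroxy-7-methoxy-8-(3-methylbut-2-enyl)chromen-4-one | COc1cc(O)c2c(=O)cc(-c3ccc(O[Si](C)(C)C(C)(C)C)cc3)oc2c1CC=C(C)C | intermediate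
11 | diisopropylsilyl bis(trifluoromethanesulfonate) | CC(C)[Si](OS(=O)(=O)C(F)(F)F)(OS(=O)(=O)C(F)(F)F)C(C)C | starting material
12 | bis(trimethylsilyl) peroxide | C[Si](C)(C)OO[Si](C)(C)C | starting material
13 | 4,5-O-(diisopropylsilylene)-bridged 7-methoxy-8-prenyl-4'-(tert-butyldimethylsilyloxy)flavylium triflate | COc1cc2O[Si](C(C)C)(C(C)C)Oc3cc(-c4ccc(O[Si](C)(C)C(C)(C)C)cc4)[o+]c(c1CC=C(C)C)c23.[O-]S(=O)(=O)C(F)(F)F | intermediate
14 | racemic 2-(trimethylsilylperoxy)-2-aryl-2H-chromene with the 4,5-O-diisopropylsilylene bridge (C3=C4 silyl enol ether) | COc1cc2O[Si](C(C)C)(C(C)C)OC3=CC(OO[Si](C)(C)C)(c4ccc(O[Si](C)(C)C(C)(C)C)cc4)Oc(c1CC=C(C)C)c23 | intermediate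
15 | 2-[4-(tert-butyldimethylsilyloxy)phenoxy]-4,5-O-(diisopropylsilylene)-7-methoxy-8-prenylbenzopyrylium triflate | COc1cc2O[Si](C(C)C)(C(C)C)Oc3cc(Oc4ccc(O[Si](C)(C)C(C)(C)C)cc4)[o+]c(c1CC=C(C)C)c23.[O-]S(=O)(=O)C(F)(F)F | intermediate
16 | 2-[4-(tert-butyldimethylsilyloxy)phenoxy]-5-hydroxy-7-methoxy-8-(3-methylbut-2-enyl)chromen-4-one | COc1cc(O)c2c(=O)cc(Oc3ccc(O[Si](C)(C)C(C)(C)C)cc3)oc2c1CC=C(C)C | intermediate
17 | 7-O-methylepimedonin G (5-hydroxy-2-(4-hydroxyphenoxy)-7-methoxy-8-(3-methylbut-2-enyl)chromen-4-one) | COc1cc(O)c2c(=O)cc(Oc3ccc(O)cc3)oc2c1CC=C(C)C | target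

**Step count**

Total steps: 6. Longest linear sequence: 6 (apigenin to target).

**Steps most likely to fail**

Step 5 (oxygen insertion). Several processes could defeat it:
- the peroxide may fail to add to the hindered, delocalized C2 cation;
- the C3 enol-ether carbon may take part (epoxide closure or alkenyl shift) instead of the aryl group migrating;
- ring A may be hydroxylated electrophilically once the neutral product is released;
- the aryloxy group may be lost by addition-elimination at C2 during the quench.

Fallback with known chemistry: the aryloxy bond is made by addition-elimination on a 2-sulfonylchromone and the prenyl group is introduced afterwards. It sets out from genkwanin 3 and returns at 16.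
- Alkaline cleavage of 3 (KOH, aqueous ethanol, reflux) would give 1-(2,6-dihydroxy-4-methoxyphenyl)ethanone F1 and 4-hydroxybenzoic acid. F1 is symmetrical, so the later ring closure is unambiguous; it is also an article of commerce and would in practice be bought.
- CS2 and excess t-BuOK in THF should convert it into 4,5-dihydroxy-7-methoxychromene-2-thione F2.
- S-Methylation with iodomethane 2 (K2CO3, acetone) should give 5-hydroxy-7-methoxy-2-(methylsulfanyl)chromen-4-one F3.
- mCPBA (CH2Cl2) should give 5-hydroxy-7-methoxy-2-(methylsulfonyl)chromen-4-one F4.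
- Excess hydroquinone (K2CO3, DMF, rt, degassed) should displace the sulfinate to give 5-hydroxy-2-(4-hydroxyphenoxy)-7-methoxychromen-4-one F5.
- Silyl chloride 4 with imidazole should give 2-[4-(tert-butyldimethylsilyloxy)phenoxy]-5-hydroxy-7-methoxychromen-4-one F6.
- Mitsunobu reaction with prenyl alcohol 6 should give 2-[4-(tert-butyldimethylsilyloxy)phenoxy]-7-methoxy-5-(3-methylbut-2-enyloxy)chromen-4-one F7.
- The Eu(fod)3-catalysed para-Claisen-Cope rearrangement, as in step 4, should then deliver 16.

Step 4 (para-Claisen-Cope). The rearrangement may stop at the ortho stage, with enolization of dienone 8 before the Cope shift giving the 6-(1,1-dimethylallyl) isomer, or the ether may ionize and lose the prenyl group.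

Fallback: the C8-prenyl bond is made by cross-coupling. It sets out from 5 and returns at 10.
- Mitsunobu methylation of the 5-OH (MeOH, PPh3, DIAD) should give 2-[4-(tert-butyldimethylsilyloxy)phenyl]-5,7-dimethoxychromen-4-one F8.
- Iodination with NIS and catalytic CF3CO2H in MeCN should go to C8, the usual position for 5,7-dialkoxyflavones, giving 2-[4-(tert-butyldimethylsilyloxy)phenyl]-8-iodo-5,7-dimethoxychromen-4-one F9.
- Stille coupling with tributyl(3-methylbut-2-enyl)stannane and the zerovalent palladium complex Pd(PPh3)4 (DMF, 90 °C) should give 2-[4-(tert-butyldimethylsilyloxy)phenyl]-5,7-dimethoxy-8-(3-methylbut-2-enyl)chromen-4-one F10.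
- Chelation-controlled cleavage of the methyl ether peri to the carbonyl with MgI2 etherate (THF, 60 °C) should give 10.

Step 1 (O7-methylation). Over-alkylation at O4' may occur, since the acidity gap between the 7-OH and the 4'-OH is modest.

Fallback: the other hydroxyls are masked first. It sets out from 1 and returns at 3.
- Ac2O and pyridine should give apigenin triacetate F11.
- Thiophenol and imidazole in NMP at 0 °C should remove only the most labile 7-acetate, giving 5,4'-di-O-acetylapigenin F12.
- Mitsunobu methylation (MeOH, PPh3, DIAD) should give 5,4'-di-O-acetyl-7-O-methylapigenin F13.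
- K2CO3 in MeOH should remove both acetates to give 3.

Further compounds
F1 | step 5 | 1-(2,6-dihydroxy-4-methoxyphenyl)ethanone | CC(=O)c1c(O)cc(OC)cc1O
F2 | step 5 | 4,5-dihydroxy-7-methoxychromene-2-thione | COc1cc(O)c2c(O)cc(=S)oc2c1
F3 | step 5 | 5-hydroxy-7-methoxy-2-(methylsulfanyl)chromen-4-one | COc1cc(O)c2c(=O)cc(SC)oc2c1
F4 | step 5 | 5-hydroxy-7-methoxy-2-(methylsulfonyl)chromen-4-one | COc1cc(O)c2c(=O)cc(S(C)(=O)=O)oc2c1
F5 | step 5 | 5-hydroxy-2-(4-hydroxyphenoxy)-7-methoxychromen-4-one | COc1cc(O)c2c(=O)cc(Oc3ccc(O)cc3)oc2c1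
F6 | step 5 | 2-[4-(tert-butyldimethylsilyloxy)phenoxy]-5-hydroxy-7-methoxychromen-4-one | COc1cc(O)c2c(=O)cc(Oc3ccc(O[Si](C)(C)C(C)(C)C)cc3)oc2c1
F7 | step 5 | 2-[4-(tert-butyldimethylsilyloxy)phenoxy]-7-methoxy-5-(3-methylbut-2-enyloxy)chromen-4-one | COc1cc(OCC=C(C)C)c2c(=O)cc(Oc3ccc(O[Si](C)(C)C(C)(C)C)cc3)oc2c1
F8 | step 4 | 2-[4-(tert-butyldimethylsilyloxy)phenyl]-5,7-dimethoxychromen-4-one | COc1cc(OC)c2c(=O)cc(-c3ccc(O[Si](C)(C)C(C)(C)C)cc3)oc2c1
F9 | step 4 | 2-[4-(tert-butyldimethylsilyloxy)phenyl]-8-iodo-5,7-dimethoxychromen-4-one | COc1cc(OC)c2c(=O)cc(-c3ccc(O[Si](C)(C)C(C)(C)C)cc3)oc2c1I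
F10 | step 4 | 2-[4-(tert-butyldimethylsilyloxy)phenyl]-5,7-dimethoxy-8-(3-methylbut-2-enyl)chromen-4-one | COc1cc(OC)c2c(=O)cc(-c3ccc(O[Si](C)(C)C(C)(C)C)cc3)oc2c1CC=C(C)C
F11 | step 1 | apigenin triacetate | CC(=O)Oc1ccc(-c2cc(=O)c3c(OC(C)=O)cc(OC(C)=O)cc3o2)cc1
F12 | step 1 | 5,4'-di-O-acetylapigenin | CC(=O)Oc1ccc(-c2cc(=O)c3c(OC(C)=O)cc(O)cc3o2)cc1
F13 | step 1 | 5,4'-di-O-acetyl-7-O-methylapigenin | CC(=O)Oc1ccc(-c2cc(=O)c3c(OC(C)=O)cc(OC)cc3o2)cc1
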